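**Plan**

- Numbering: lactone carbonyl C1, ring oxygen O2, C3 (CH3), C4 (OAc), arene C4a–C8a. Cuts, in retrosynthetic order: the O6–geranyl ether; the two phenol protecting groups; the lactone C1–O2 bond (back to an N,N-diisopropylbenzamide); then, together, C1–C8a and C3–C4.
- Enabling feature: in the hetero ring, C3–O2–C1 is an oxygen-bearing carbon that carries its own acyl carbon, and C4–C4a–C8a is an aldehyde carbon next to the arene carbon ortho to it. C3 and C4 are both oxygenated carbons, so C3 is used with reversed polarity, as an α-oxy carbanion whose carbamate carbon is C1.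
- Forward: 3,5-dihydroxybenzaldehyde is taken in five steps to the ortho-silyl aldehyde 9. In step 6 lithiated ethyl carbamate adds to the aldehyde (C3–C4), silicon moves from C8a to O4, and the aryl anion so released takes the carbamoyl carbon from O2 (C1–C8a); silicon then moves on to O2 and O4 is acetylated in the same flask.
- The hetero ring is closed afterwards (O2 onto the activated C1, step 7); the isopropyl ethers are then cleaved and O6 is geranylated (the 8-OH is hydrogen-bonded to C1=O).
- Stereochemistry: C3 from (+)-sparteine-directed deprotonation of the carbamate and retentive addition; C4 from the facial selectivity of that addition; no later step touches either centre.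

Key step: step 6

Assumption: ethyl N,N-diisopropylcarbamate, geranyl bromide and (+)-sparteine are purchased; the cytisine-derived (+)-sparteine surrogate would serve in the same way.

**Route**

Step 1
Reactants: 1 3,5-dihydroxybenzaldehyde
Product: 2 3,5-diisopropoxybenzaldehyde
Conditions: 2-bromopropane, K2CO3, DMF, 60 °C
Reagents that add atoms: 2-bromopropane CC(C)Br
Why: Williamson ether synthesis on both phenols; isopropyl ethers are inert to the alkyllithium and Tf2O steps, carry no second oxygen that could reach the activated amide of step 7, and can be cleaved by BCl3 beside a methyl ether.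

Step 2
Reactants: 2 3,5-diisopropoxybenzaldehyde
Product: 3 2-bromo-3,5-diisopropoxybenzaldehyde
Conditions: NBS, MeCN, 0 °C → rt
Reagents that add atoms: N-bromosuccinimide O=C1CCC(=O)N1Br
Why: Electrophilic aromatic bromination; the two equivalent positions ortho to the formyl group and para to an isopropoxy group should react in preference to the position flanked by both isopropoxy groups, as in the bromination of 3,5-dialkoxybenzaldehydes.

Step 3
Reactants: 3 2-bromo-3,5-diisopropoxybenzaldehyde
Product: 4 3,5-diisopropoxy-2-methoxybenzaldehyde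
Conditions: NaOMe, CuBr (10 mol %), MeOH/DMF, 90 °C
Reagents that add atoms: sodium methoxide [Na+].[O-]C
Why: Ullmann-type copper-catalysed methoxylation of an aryl bromide activated by the ortho formyl group installs the C5 methyl ether.

Step 4
Reactants: 4 3,5-diisopropoxy-2-methoxybenzaldehyde
Product: 5 2-bromo-3,5-diisopropoxy-6-methoxybenzaldehyde
Conditions: NBS, MeCN, 0 °C → rt
Reagents that add atoms: N-bromosuccinimide O=C1CCC(=O)N1Br
Why: Second electrophilic aromatic bromination at the one remaining position ortho to the formyl group and para to an isopropoxy group, the site between the two isopropoxy groups being shielded.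

Step 5
Reactants: 5 2-bromo-3,5-diisopropoxy-6-methoxybenzaldehyde
Product: 9 3,5-diisopropoxy-2-methoxy-6-(triethylsilyl)benzaldehyde, via lithium amino alkoxide 6 (not isolated), via aryllithium 7 (not isolated), via silylated amino alkoxide 8 (not isolated)
Conditions: LiN(Me)CH2CH2NMe2 (from MeNHCH2CH2NMe2, n-BuLi), THF, −78 °C; n-BuLi, −78 °C; Et3SiCl, −78 → −20 °C; H2O
Reagents that add atoms: chlorotriethylsilane CC[Si](Cl)(CC)CC
Why: Addition of the lithium amide masks the aldehyde as an α-amino alkoxide, so that bromine–lithium exchange and silylation of the aryllithium can follow in the same flask, and water returns the aldehyde; without a polar additive and below −20 °C the silyl group should stay on carbon.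

Step 6
Reactants: 9 3,5-diisopropoxy-2-methoxy-6-(triethylsilyl)benzaldehyde, 10 ethyl N,N-diisopropylcarbamate
Product: 17 (1S,2S)-1-[2-(diisopropylcarbamoyl)-3,5-diisopropoxy-6-methoxyphenyl]-2-(triethylsilyloxy)propyl acetate, via lithiated carbamate 11 (not isolated), via lithium alkoxide 12 (not isolated), via aryllithium 13 (not isolated), via tetrahedral adduct 14 (not isolated), via amide alkoxide 15 (not isolated), via benzylic alkoxide 16 (not isolated)
Conditions: 10, sec-BuLi, (+)-sparteine, Et2O, −78 °C, 5 h; then 9, −78 °C; then THF/HMPA, −78 → −20 °C; then Ac2O, −78 °C → rt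
Reagents that add atoms: acetic anhydride CC(=O)OC(C)=O
Why: Proposed new method: the configurationally stable lithium carbanion 11 should add to the aldehyde of 9 with retention (bond C3–C4); when HMPA is added, alkoxide 12 attacks the neighbouring silicon, the [1,4]-Brook shift from C8a to O4 frees aryllithium 13, and 13 adds to the carbamate carbonyl held in a six-membered array (bond C1–C8a), adduct 14 opening to amide 15; a 1,4-shift of silicon from O4 to O2 then gives the benzylic alkoxide 16, which Ac2O acetylates. The closest known reactions are the anion relay of ortho-silyl benzaldehydes (carbonyl addition, Brook rearrangement, capture of the aryl anion) and the anionic homo-Fries migration of a carbamoyl group to an ortho-lithiated arene; their union into a formal [3+3] assembly from a C3–O2–C1 donor–acceptor and a C4/C8a acceptor–donor has no precedent. No ring is left in 17: the only closure is the transient six-membered adduct 14, formed 6-exo-trig and reopened at C1–O2. C3 is set by (+)-sparteine, which guides sec-BuLi to one enantiotopic proton of 10, and is kept because the addition is retentive; C4 is set in that addition, where a lithium-bridged four-centre transition state that holds the 2,6-disubstituted aryl group away from the carbamoyloxy group should favour the (1S,2S) adduct, the minor carbinol epimer being removed by chromatography of 17. The step needs 13 to be acylated before it is protonated or moved to C7, which the intramolecular delivery should secure, and it needs silicon on O2 and acetyl on O4, which is a thermodynamic outcome (benzylic alkoxide chelated by the amide and methoxy oxygens, silicon on the less hindered oxygen) that even a prior 1,2-migration of the carbamoyl group cannot change, since all paths end in 16.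

Step 7
Reactants: 17 (1S,2S)-1-[2-(diisopropylcarbamoyl)-3,5-diisopropoxy-6-methoxyphenyl]-2-(triethylsilyloxy)propyl acetate
Product: 20 (3S,4S)-6,8-diisopropoxy-5-methoxy-3-methyl-1-oxoisochroman-4-yl acetate, via O-triflyl iminium triflate 18 (not isolated), via cyclic iminium ether triflate 19 (not isolated)
Conditions: Tf2O, 2-fluoropyridine, CH2Cl2, −78 → 0 °C; then aq. NaH2PO4 (pH 5), rt
Reagents that add atoms: water O
Why: Electrophilic amide activation: Tf2O should O-sulfonylate the twisted tertiary benzamide, the silyl ether oxygen closes 6-exo-trig onto the O-triflyl iminium carbon with loss of Et3SiOTf, and the resulting imidate salt hydrolyses at pH 5 with loss of the amine (imidate salt to ester), so that the lactone forms under kinetic control with O4 blocked as acetate and both stereocentres untouched.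

Step 8
Reactants: 20 (3S,4S)-6,8-diisopropoxy-5-methoxy-3-methyl-1-oxoisochroman-4-yl acetate
Product: 21 (3S,4S)-6,8-dihydroxy-5-methoxy-3-methyl-1-oxoisochroman-4-yl acetate
Conditions: BCl3, CH2Cl2, −78 → 0 °C; then H2O
Reagents that add atoms: none
Why: Lewis acid cleavage of aryl isopropyl ethers by BCl3 (chloride attacks the secondary alkyl group of the boron-bound ether), a dealkylation that should leave the C5 methyl ether, the lactone and the acetate intact at low temperature.

Step 9
Reactants: 21 (3S,4S)-6,8-dihydroxy-5-methoxy-3-methyl-1-oxoisochroman-4-yl acetate, 22 geranyl bromide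
Product: 23 (3S,4S)-6-[(2E)-3,7-dimethylocta-2,6-dienyloxy]-8-hydroxy-5-methoxy-3-methyl-1-oxoisochroman-4-yl acetate
Conditions: K2CO3, acetone, rt
Reagents that add atoms: none
Why: Williamson ether synthesis at the more acidic 6-hydroxyl (para to the lactone carbonyl), the 8-hydroxyl being held in a hydrogen bond to that carbonyl, with SN2 displacement at the primary allylic bromide keeping the E double bond.

**Compound list**

1 | 3,5-dihydroxybenzaldehyde | O=Cc1cc(O)cc(O)c1 | starting material
2 | 3,5-diisopropoxybenzaldehyde | O=Cc1cc(OC(C)C)cc(OC(C)C)c1 | intermediate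
3 | 2-bromo-3,5-diisopropoxybenzaldehyde | O=Cc1cc(OC(C)C)cc(OC(C)C)c1Br | intermediate
4 | 3,5-diisopropoxy-2-methoxybenzaldehyde | O=Cc1cc(OC(C)C)cc(OC(C)C)c1OC | intermediate
5 | 2-bromo-3,5-diisopropoxy-6-methoxybenzaldehyde | O=Cc1c(OC)c(OC(C)C)cc(OC(C)C)c1Br | intermediate
6 | lithium (2-bromo-3,5-diisopropoxy-6-methoxyphenyl){[2-(dimethylamino)ethyl](methyl)amino}methanolate (racemic, not isolated) | [Li]OC(N(C)CCN(C)C)c1c(OC)c(OC(C)C)cc(OC(C)C)c1Br | intermediate
7 | lithium {[2-(dimethylamino)ethyl](methyl)amino}(2-lithio-3,5-diisopropoxy-6-methoxyphenyl)methanolate (not isolated) | [Li]OC(N(C)CCN(C)C)c1c(OC)c(OC(C)C)cc(OC(C)C)c1[Li] | intermediate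
8 | lithium {[2-(dimethylamino)ethyl](methyl)amino}[3,5-diisopropoxy-2-methoxy-6-(triethylsilyl)phenyl]methanolate (not isolated) | [Li]OC(N(C)CCN(C)C)c1c(OC)c(OC(C)C)cc(OC(C)C)c1[Si](CC)(CC)CC | intermediate
9 | 3,5-diisopropoxy-2-methoxy-6-(triethylsilyl)benzaldehyde | O=Cc1c(OC)c(OC(C)C)cc(OC(C)C)c1[Si](CC)(CC)CC | intermediate
10 | ethyl N,N-diisopropylcarbamate | CCOC(=O)N(C(C)C)C(C)C | starting material
11 | (R)-1-lithioethyl N,N-diisopropylcarbamate, as its (+)-sparteine complex (not isolated) | C[C@@H]([Li])OC(=O)N(C(C)C)C(C)C | intermediate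
12 | lithium (1S,2S)-2-(diisopropylcarbamoyloxy)-1-[3,5-diisopropoxy-2-methoxy-6-(triethylsilyl)phenyl]propan-1-olate (not isolated) | COc1c(OC(C)C)cc(OC(C)C)c([Si](CC)(CC)CC)c1[C@H](O[Li])[C@H](C)OC(=O)N(C(C)C)C(C)C | intermediate
13 | (1S,2S)-1-(2-lithio-3,5-diisopropoxy-6-methoxyphenyl)-1-(triethylsilyloxy)propan-2-yl N,N-diisopropylcarbamate (not isolated) | COc1c(OC(C)C)cc(OC(C)C)c([Li])c1[C@H](O[Si](CC)(CC)CC)[C@H](C)OC(=O)N(C(C)C)C(C)C | intermediate
14 | lithium (3S,4S)-1-(diisopropylamino)-6,8-diisopropoxy-5-methoxy-3-methyl-4-(triethylsilyloxy)isochroman-1-olate (not isolated) | COc1c(OC(C)C)cc(OC(C)C)c2c1[C@H](O[Si](CC)(CC)CC)[C@H](C)OC2(O[Li])N(C(C)C)C(C)C | intermediate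
15 | lithium (1S,2S)-1-[2-(diisopropylcarbamoyl)-3,5-diisopropoxy-6-methoxyphenyl]-1-(triethylsilyloxy)propan-2-olate (not isolated) | COc1c(OC(C)C)cc(OC(C)C)c(C(=O)N(C(C)C)C(C)C)c1[C@H](O[Si](CC)(CC)CC)[C@H](C)O[Li] | intermediate
16 | lithium (1S,2S)-1-[2-(diisopropylcarbamoyl)-3,5-diisopropoxy-6-methoxyphenyl]-2-(triethylsilyloxy)propan-1-olate (not isolated) | COc1c(OC(C)C)cc(OC(C)C)c(C(=O)N(C(C)C)C(C)C)c1[C@H](O[Li])[C@H](C)O[Si](CC)(CC)CC | intermediate
17 | (1S,2S)-1-[2-(diisopropylcarbamoyl)-3,5-diisopropoxy-6-methoxyphenyl]-2-(triethylsilyloxy)propyl acetate | COc1c(OC(C)C)cc(OC(C)C)c(C(=O)N(C(C)C)C(C)C)c1[C@H](OC(C)=O)[C@H](C)O[Si](CC)(CC)CC | intermediate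
18 | O-triflyl iminium triflate of amide 17 (not isolated) | COc1c(OC(C)C)cc(OC(C)C)c(C(OS(=O)(=O)C(F)(F)F)=[N+](C(C)C)C(C)C)c1[C@H](OC(C)=O)[C@H](C)O[Si](CC)(CC)CC.[O-]S(=O)(=O)C(F)(F)F | intermediate
19 | [(3S,4S)-4-acetoxy-6,8-diisopropoxy-5-methoxy-3-methylisochroman-1-ylidene]diisopropylammonium triflate (not isolated) | COc1c(OC(C)C)cc(OC(C)C)c2c1[C@H](OC(C)=O)[C@H](C)OC2=[N+](C(C)C)C(C)C.[O-]S(=O)(=O)C(F)(F)F | intermediate
20 | (3S,4S)-6,8-diisopropoxy-5-methoxy-3-methyl-1-oxoisochroman-4-yl acetate | COc1c(OC(C)C)cc(OC(C)C)c2c1[C@H](OC(C)=O)[C@H](C)OC2=O | intermediate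
21 | (3S,4S)-6,8-dihydroxy-5-methoxy-3-methyl-1-oxoisochroman-4-yl acetate | COc1c(O)cc(O)c2c1[C@H](OC(C)=O)[C@H](C)OC2=O | intermediate
22 | geranyl bromide, (2E)-1-bromo-3,7-dimethylocta-2,6-diene | BrC/C=C(\C)CCC=C(C)C | starting material
23 | (3S,4S)-6-[(2E)-3,7-dimethylocta-2,6-dienyloxy]-8-hydroxy-5-methoxy-3-methyl-1-oxoisochroman-4-yl acetate (cis) | COc1c(OC/C=C(\C)CCC=C(C)C)cc(O)c2c1[C@H](OC(C)=O)[C@H](C)OC2=O | target

**Count and risks**

Total steps: 9. Longest linear sequence: 9 steps (1 → 23).

Step 6. The aryl anion may be protonated or shifted to C7 before it is acylated, which would leave a desilylated carbamate. The addition to the hindered aldehyde may show poor facial selectivity. If the silyl shift from O4 to O2 is incomplete, the acetyl group would land on the wrong oxygen. The fallback uses stepwise, known anionic chemistry and sets out from 5. The lithiated carbamate 11 (made as in step 6) is added to 5 (Et2O, −78 °C, AcOH quench) to give the hydroxy carbamate (2S)-1-(2-bromo-3,5-diisopropoxy-6-methoxyphenyl)-1-hydroxypropan-2-yl N,N-diisopropylcarbamate F1 as both carbinol epimers. t-BuLi (3 equiv, THF, −78 → 0 °C) deprotonates the hydroxyl and exchanges bromine for lithium, and the aryllithium takes the carbamoyl group in an anionic homo-Fries shift to give the diol amide 2-[(2S)-1,2-dihydroxypropyl]-4,6-diisopropoxy-3-methoxy-N,N-diisopropylbenzamide F2. Et3SiCl and imidazole silylate the less hindered, non-benzylic hydroxyl to give 2-[(2S)-1-hydroxy-2-(triethylsilyloxy)propyl]-4,6-diisopropoxy-3-methoxy-N,N-diisopropylbenzamide F3, whose carbinol epimers are separated. The (1S) epimer is acetylated (Ac2O, DMAP, pyridine) and the (1R) epimer is esterified with inversion (AcOH, PPh3, DIAD, Mitsunobu reaction); both come back to the route at 17.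

Step 7. O-sulfonylation of the hindered amide may be slow, so that Tf2O attacks the electron-rich ring or the silyl ether instead. The iminium ether may also reopen at C1–O2 on hydrolysis and return a hydroxy amide. The fallback is reductive and sets out from 17. Cp2Zr(H)Cl (THF, rt) reduces the tertiary amide, beside the acetate, to the aldehyde (1S,2S)-1-(2-formyl-3,5-diisopropoxy-6-methoxyphenyl)-2-(triethylsilyloxy)propyl acetate F4. HF·pyridine removes the silyl group and the freed hydroxyl closes onto the aldehyde to give the lactol (3S,4S)-1-hydroxy-6,8-diisopropoxy-5-methoxy-3-methylisochroman-4-yl acetate F5. Oxidation (TEMPO, PhI(OAc)2) comes back to the route at 20.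

Step 5. Silylation of the doubly ortho-substituted aryllithium may be slow, which would return debrominated aldehyde. The silyl group may also move to the neighbouring alkoxide oxygen and be lost on work-up. The fallback delivers silicon intramolecularly and sets out from 5. NaBH4 (MeOH) gives the benzyl alcohol (2-bromo-3,5-diisopropoxy-6-methoxyphenyl)methanol F6, and Et3SiCl with imidazole gives the silyl ether [(2-bromo-3,5-diisopropoxy-6-methoxybenzyl)oxy]triethylsilane F7. t-BuLi (2 equiv, THF, −78 °C → rt) exchanges bromine for lithium and the silyl group moves from oxygen to the ring carbon (retro-[1,4]-Brook rearrangement) to give [3,5-diisopropoxy-2-methoxy-6-(triethylsilyl)phenyl]methanol F8. MnO2 (CH2Cl2) oxidises the benzylic alcohol and comes back to the route at 9.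

**Further compounds**

F1 | step 6 | (2S)-1-(2-bromo-3,5-diisopropoxy-6-methoxyphenyl)-1-hydroxypropan-2-yl N,N-diisopropylcarbamate (both carbinol epimers) | COc1c(OC(C)C)cc(OC(C)C)c(Br)c1C(O)[C@H](C)OC(=O)N(C(C)C)C(C)C
F2 | step 6 | 2-[(2S)-1,2-dihydroxypropyl]-4,6-diisopropoxy-3-methoxy-N,N-diisopropylbenzamide (both carbinol epimers) | COc1c(OC(C)C)cc(OC(C)C)c(C(=O)N(C(C)C)C(C)C)c1C(O)[C@H](C)O
F3 | step 6 | 2-[(2S)-1-hydroxy-2-(triethylsilyloxy)propyl]-4,6-diisopropoxy-3-methoxy-N,N-diisopropylbenzamide (carbinol epimers, separated) | COc1c(OC(C)C)cc(OC(C)C)c(C(=O)N(C(C)C)C(C)C)c1C(O)[C@H](C)O[Si](CC)(CC)CC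
F4 | step 7 | (1S,2S)-1-(2-formyl-3,5-diisopropoxy-6-methoxyphenyl)-2-(triethylsilyloxy)propyl acetate | COc1c(OC(C)C)cc(OC(C)C)c(C=O)c1[C@H](OC(C)=O)[C@H](C)O[Si](CC)(CC)CC
F5 | step 7 | (3S,4S)-1-hydroxy-6,8-diisopropoxy-5-methoxy-3-methylisochroman-4-yl acetate (lactol, both anomers) | COc1c(OC(C)C)cc(OC(C)C)c2c1[C@H](OC(C)=O)[C@H](C)OC2O
F6 | step 5 | (2-bromo-3,5-diisopropoxy-6-methoxyphenyl)methanol | OCc1c(OC)c(OC(C)C)cc(OC(C)C)c1Br
F7 | step 5 | [(2-bromo-3,5-diisopropoxy-6-methoxybenzyl)oxy]triethylsilane | CC[Si](CC)(CC)OCc1c(OC)c(OC(C)C)cc(OC(C)C)c1Br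
F8 | step 5 | [3,5-diisopropoxy-2-methoxy-6-(triethylsilyl)phenyl]methanol | OCc1c(OC)c(OC(C)C)cc(OC(C)C)c1[Si](CC)(CC)CC
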